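**Numbering.** Tetralin numbering is used for the target and for the atoms that become it: C1 (aryl-bearing), C2, C3, C4, C4a, C5–C8, C8a. C2a and C3a are the CH2O carbons on C2 and C3, with oxygens O2a and O3a. Ring A is the fused arene, ring B is C1–C2–C3–C4–C4a–C8a, ring C is the pendant aryl group.

**Remark on the chemistry.** The target is drawn as the free hydrogen sulfate; the sulfate is carried as its sodium salt and protonated only in the last operation. C1 of compounds 10–14 is a mixture of epimers by design and is written without a descriptor.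

## Analysis of the target

The target is a 1-aryl-1,2,3,4-tetrahydronaphthalene of the lyoniresinol type. Ring B is fused to a pentasubstituted ring A (C5–H, C6–OMe, C7–OH, C8–OMe), and carries a 4-hydroxy-3,5-dimethoxyphenyl group (ring C) on C1, CH2OSO3H (C2a) on C2 and CH2OH (C3a) on C3. The three contiguous stereocentres are (1R,2S,3S) and all-trans: the aryl group on C1 is anti to the C2a arm, and the C2a arm is anti to the C3a arm. C1 is a doubly benzylic methine crowded by the peri methoxy group on C8 and cannot be corrected by enolisation once it is set. The two primary CH2O groups differ only in their distance from C1, yet only O2a, the more hindered one, carries the sulfate, and two phenols compete for any sulfating agent. The sensitive groups are the monoalkyl hydrogen sulfate (labile as the free acid) and the two electron-rich phenols (oxidation, quinone methide formation at C1). The difficulty is therefore threefold: absolute control of three centres, distinction of O2a from O3a, and a sulfate that must arrive late.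

The feature the route exploits is the C1–C2 bond of ring B together with the chain C2a–C2–C3–C3a. If a nitrogen atom is placed into the C1–C2 bond, that chain becomes the four carbons of L-aspartic acid (C2a and C3a are its two carboxyl carbons, C2 is Cα with its natural configuration, C3 is Cβ), and ring B becomes a 2-benzazepine. The nitrogen then sits between a diarylmethyl carbon (C1), the kind of carbon from which nitrogen is extruded most easily, and the pool stereocentre C2.

## Retrosynthetic reasoning

**19 ⇒ 17 ⇒ 16 (O–S bond, benzyl ethers).** The sulfate is placed on the last-but-one compound, on the only free hydroxyl of 16. Both phenols and O3a are benzyl ethers, which fall in one hydrogenolysis that a sulfate monoester anion survives. This removes any need for a selective sulfation; the forward route must deliver 16 with O2a free and O3a masked.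

**16 ⇒ 12 (C1–C2 bond cut, one nitrogen inserted).** Ring B of 16 is traced back to the seven-membered azacycle of 12, in which NH bridges C1 and C2. The cut is made here and not elsewhere for three reasons: C1 is diarylmethyl (weak C–N bond, stabilised radical, no β-hydrogen), C2 is the carbon that carries nitrogen in an amino acid, and C1 becomes planar on the way, so both C1 epimers of 12 give the same product. What is gained is that C1 need not be controlled in any earlier step, that C2 comes from the chiral pool, and that 12 has one defined stereocentre fewer than 16 and can be assembled by amine chemistry. The forward reaction has to aminate a hindered nitrogen, lose N2 and join C1 to C2 with retention at C2 and with the aryl group anti to the C2a arm.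

**12 ⇒ 11 ⇒ 10 ⇒ 8 + 1 (C1–N and C1–C8a bonds).** Both bonds to C1 come from the aldehyde carbon of 1 in an N-acyliminium Friedel–Crafts closure of the seven-membered ring. The carbamate ring of 8 does three jobs: it makes the iminium ion electrophilic enough for a seven-membered closure, it holds N and O2a together, and it leaves O3a as the only hydroxyl of 10, which is benzylated to 11 before hydrolysis to 12 frees N–H and O2a–H at once. The two ortho positions of ring A are equivalent, so the closure has no regiochemistry to solve.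

**8 ⇒ 7 ⇒ 6 (carbamate ring, lactone).** The oxazolidinone of 8 forms from the Boc group and O2a of diol 7, which is the reduction product of lactone 6. The distinction of the two arms arises here from constitution alone: O2a is 1,2 to nitrogen, O3a is 1,3.

**6 ⇒ 4 + 3, and 3 ⇐ 2 ⇐ 1 (C3–C4 bond).** The benzylic bond C3–C4 is made by alkylating the dianion of the commercial amino-acid-pool lactone 4 with bromide 3, anti to nitrogen, which sets C3. Bromide 3 comes from aldehyde 1 in two steps, so 1 supplies both aryl rings.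

## Alternatives that were turned down

**Alternative 1:** the textbook disconnection at C1–C8a. An α-(aryl-hydroxymethyl)-β-benzyl lactone A1 is ionised with acid and the benzylic cation closes ring B by Friedel–Crafts alkylation to the trans-fused aryltetralin lactone A2. The closure itself is reliable and trans-selective. It was turned down because A1 needs an auxiliary- or catalyst-controlled synthesis of an enantiopure β-benzyl lactone followed by an aldol reaction, and because A2 has its carbonyl on the C2 arm. After reduction both arms are CH2OH, so sulfating O2a alone needs an open–protect–reduce detour of about four steps. The cut also offers nothing for C2 and C3 beyond what an auxiliary provides. It is kept as the fallback for the key step.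

**Alternative 2:** the biomimetic disconnection at C2–C3 and C1–C8a. Two sinapate ester units are coupled oxidatively (phenoxy radical β–β coupling, then closure of one quinone methide onto the other arene) to the dihydronaphthalene diester A3 in a single operation. It was turned down for three reasons. The C2–C3 bond forms between two planar radicals far from any ester-borne chiral group, so A3 is expected racemic or of low enantiomeric purity. The C3=C4 double bond must then be reduced with control of C3. The two ester carbons are at the same oxidation level beside free phenols, so the route has no handle for placing the sulfate on O2a.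

**Alternative 3:** the cycloaddition disconnection at C1–C2 and C3–C4. Cyclic sulfone A4 loses SO2 on heating to an α-aryl-ortho-quinodimethane, which adds a fumarate diester to give the tetralin diester A5. It was turned down for three reasons. The ester next to C1 must react exo to give the 1,2-trans relationship, whereas secondary orbital overlap favours endo, and a wrong C1 cannot be repaired. Facial control needs a chiral ester auxiliary that is later removed. A4, on a pentasubstituted ring, costs five to six steps, and A5 again ends in two equivalent arms.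

Key step: step 9

## Route

**Step 1**
Reactants: 1 4-(benzyloxy)-3,5-dimethoxybenzaldehyde
Product: 2 [4-(benzyloxy)-3,5-dimethoxyphenyl]methanol
Conditions: NaBH4, MeOH, 0 °C
Reagents that add atoms: none
Why: Borohydride reduction of an aryl aldehyde; the aryl benzyl ether is inert to hydride.

**Step 2**
Reactants: 2 [4-(benzyloxy)-3,5-dimethoxyphenyl]methanol
Product: 3 2-(benzyloxy)-5-(bromomethyl)-1,3-dimethoxybenzene
Conditions: PBr3 (0.4 equiv), CH2Cl2, 0 °C; used without storage
Reagents that add atoms: phosphorus tribromide, BrP(Br)Br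
Why: Conversion of an electron-rich benzylic alcohol into the bromide through its phosphite ester; the reaction is fast at 0 °C, which spares the aryl benzyl ether.

**Step 3**
Reactants: 4 tert-butyl N-[(3S)-5-oxooxolan-3-yl]carbamate; 3 2-(benzyloxy)-5-(bromomethyl)-1,3-dimethoxybenzene
Product: 6 tert-butyl N-[(3S,4S)-4-{[4-(benzyloxy)-3,5-dimethoxyphenyl]methyl}-5-oxooxolan-3-yl]carbamate, via dilithio dianion 5 (not isolated)
Conditions: LiHMDS (2.1 equiv), THF, −78 °C; then 3, DMPU, −78 → −40 °C; H2O
Reagents that add atoms: none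
Why: Enolate alkylation of a β-amino lactone as its N,O-dianion; deprotonating the carbamate first prevents β-elimination of nitrogen. The benzylic bromide enters anti to the N(Li)Boc group on the neighbouring ring carbon, which sets C3 trans to nitrogen, (3S,4S).

**Step 4**
Reactants: 6 tert-butyl N-[(3S,4S)-4-{[4-(benzyloxy)-3,5-dimethoxyphenyl]methyl}-5-oxooxolan-3-yl]carbamate
Product: 7 tert-butyl N-[(2S,3S)-3-{[4-(benzyloxy)-3,5-dimethoxyphenyl]methyl}-1,4-dihydroxybutan-2-yl]carbamate
Conditions: LiBH4 (2 equiv), THF, 0 °C → rt; aqueous work-up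
Reagents that add atoms: none
Why: Reduction of a lactone to the diol by lithium borohydride, which leaves the Boc carbamate and the benzyl ether alone; neither stereocentre is touched.

**Step 5**
Reactants: 7 tert-butyl N-[(2S,3S)-3-{[4-(benzyloxy)-3,5-dimethoxyphenyl]methyl}-1,4-dihydroxybutan-2-yl]carbamate
Product: 8 (4S)-4-[(2S)-1-[4-(benzyloxy)-3,5-dimethoxyphenyl]-3-hydroxypropan-2-yl]-1,3-oxazolidin-2-one
Conditions: NaH (1.2 equiv), THF, 0 °C → rt; H2O
Reagents that add atoms: none
Why: Intramolecular carbamate exchange: the O2a alkoxide attacks the Boc carbonyl in a 5-exo closure and tert-butoxide leaves. The five-membered closure should outrun the six-membered one through O3a, and deprotonation of the product N–H removes the carbonyl from further exchange, so O2a is locked and O3a stays free.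

**Step 6**
Reactants: 8 (4S)-4-[(2S)-1-[4-(benzyloxy)-3,5-dimethoxyphenyl]-3-hydroxypropan-2-yl]-1,3-oxazolidin-2-one; 1 4-(benzyloxy)-3,5-dimethoxybenzaldehyde
Product: 10 cyclic carbamate linking N2 to the 3-CH2O of [(3S,4S)-8-(benzyloxy)-1-[4-(benzyloxy)-3,5-dimethoxyphenyl]-7,9-dimethoxy-2,3,4,5-tetrahydro-1H-2-benzazepine-3,4-diyl]dimethanol (4-CH2OH free; both C1 epimers), via N-acyliminium ion 9 (not isolated)
Conditions: TFA (5 equiv), CH2Cl2, 4 Å MS, 0 °C → rt; NaHCO3/MeOH work-up
Reagents that add atoms: none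
Why: Pictet–Spengler-type amidoalkylation: the carbamate N–H and the aldehyde give an N-acyliminium ion, which ring A attacks at the position ortho to the side chain (para and ortho to methoxy groups) to close the seven-membered ring. The two ortho positions of ring A are equivalent, and the configuration formed at C1 is irrelevant because step 9 erases it.

**Step 7**
Reactants: 10 (the tricyclic carbamate with free 4-CH2OH)
Product: 11 cyclic carbamate linking N2 to the 3-CH2O of [(3S,4S)-8-(benzyloxy)-1-[4-(benzyloxy)-3,5-dimethoxyphenyl]-4-[(benzyloxy)methyl]-7,9-dimethoxy-2,3,4,5-tetrahydro-1H-2-benzazepin-3-yl]methanol (both C1 epimers)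
Conditions: NaH (1.3 equiv), BnBr (1.2 equiv), Bu4NI (cat.), THF/DMF, 0 °C → rt
Reagents that add atoms: benzyl bromide, BrCc1ccccc1
Why: Williamson etherification of the only hydroxyl; the carbamate nitrogen is fully substituted, so O3a is benzylated without competition.

**Step 8**
Reactants: 11 (the benzylated tricyclic carbamate)
Product: 12 [(3S,4S)-8-(benzyloxy)-1-[4-(benzyloxy)-3,5-dimethoxyphenyl]-4-[(benzyloxy)methyl]-7,9-dimethoxy-2,3,4,5-tetrahydro-1H-2-benzazepin-3-yl]methanol (both C1 epimers)
Conditions: KOH (10 equiv), EtOH/H2O 4:1, 85 °C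
Reagents that add atoms: none
Why: Basic hydrolysis of an N-substituted oxazolidinone; the carbonyl leaves as carbonate and frees the secondary amine and O2a–H together, while benzyl and methyl ethers are stable to hydroxide.

**Step 9**
Reactants: 12 [(3S,4S)-8-(benzyloxy)-1-[4-(benzyloxy)-3,5-dimethoxyphenyl]-4-[(benzyloxy)methyl]-7,9-dimethoxy-2,3,4,5-tetrahydro-1H-2-benzazepin-3-yl]methanol
Product: 16 [(1R,2S,3S)-7-(benzyloxy)-1-[4-(benzyloxy)-3,5-dimethoxyphenyl]-3-[(benzyloxy)methyl]-6,8-dimethoxy-1,2,3,4-tetrahydronaphthalen-2-yl]methanol, via hydrazide adduct 13 (not isolated), via isodiazene 14 (not isolated), via 1,6-diradical 15 (not isolated)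
Conditions: N-(benzyloxy)-N-(pivaloyloxy)-4-(trifluoromethyl)benzamide (1.5 equiv), THF, 45 °C
Reagents that add atoms: none
Why: The amine nitrogen attacks the electrophilic nitrogen of the anomeric amide and displaces pivalate (13); the benzyloxy group then migrates to the acyl carbon, the ester leaves and isodiazene 14 remains. Loss of N2 starts at the weak C1–N bond (diarylmethyl) and gives the singlet 1,6-diradical 15, which collapses by C1–C2 bond formation. The closest known reaction type is the nitrogen deletion of secondary amines through isodiazenes, which contracts α-aryl and benzo-fused azacycles by one atom. Ring B closes by radical–radical recombination inside a tethered pair, a contraction of the seven-membered azacycle to the six-membered carbocycle, for which Baldwin's rules do not apply. C3 is untouched; C2 becomes a planar radical but is expected to bond on the face that nitrogen has just left, and this retention is also the arrangement in which the C2a and C3a arms stay anti on the forming half-chair. C1 is a planar diarylmethyl radical whatever the configuration of 12, so both epimers converge, and it should bond with its aryl group anti to the C2a arm, the less crowded of the two approaches. The step needs recombination to win over intramolecular hydrogen transfer and amination of nitrogen to win over reaction at the free hydroxyl; the first is helped by C1 having no β-hydrogen and by the short tether, the second by the far higher nucleophilicity of the amine.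

**Step 10**
Reactants: 16 [(1R,2S,3S)-7-(benzyloxy)-1-[4-(benzyloxy)-3,5-dimethoxyphenyl]-3-[(benzyloxy)methyl]-6,8-dimethoxy-1,2,3,4-tetrahydronaphthalen-2-yl]methanol
Product: 17 sodium [(1R,2S,3S)-7-(benzyloxy)-1-[4-(benzyloxy)-3,5-dimethoxyphenyl]-3-[(benzyloxy)methyl]-6,8-dimethoxy-1,2,3,4-tetrahydronaphthalen-2-yl]methyl sulfate
Conditions: SO3·pyridine (3 equiv), pyridine, rt; then aq. NaHCO3
Reagents that add atoms: sulfur trioxide–pyridine complex, [O-]S(=O)(=O)[n+]1ccccc1; sodium hydrogen carbonate, [Na+].OC([O-])=O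
Why: O-Sulfation of a primary alcohol with an amine–SO3 complex; O2a–H is the only hydroxyl in 16, so no selectivity is asked of the reagent.

**Step 11**
Reactants: 17 sodium [(1R,2S,3S)-7-(benzyloxy)-1-[4-(benzyloxy)-3,5-dimethoxyphenyl]-3-[(benzyloxy)methyl]-6,8-dimethoxy-1,2,3,4-tetrahydronaphthalen-2-yl]methyl sulfate
Product: 19 [(1R,2S,3S)-7-hydroxy-1-(4-hydroxy-3,5-dimethoxyphenyl)-3-(hydroxymethyl)-6,8-dimethoxy-1,2,3,4-tetrahydronaphthalen-2-yl]methyl hydrogen sulfate, via sodium salt 18 (not isolated)
Conditions: H2 (1 atm), 10% Pd/C, MeOH/THF, rt; filter; then aq. HCl (1.0 equiv), 0 °C, desalt on C18 and lyophilise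
Reagents that add atoms: none
Why: Hydrogenolysis of two aryl benzyl ethers and one alkyl benzyl ether; the C1–aryl and C4–aryl bonds are C–C bonds and the primary sulfate monoester anion is not reduced. One equivalent of acid at 0 °C then gives the hydrogen sulfate without exposing it to excess acid.

## Compound list

1 | 4-(benzyloxy)-3,5-dimethoxybenzaldehyde | COc1cc(C=O)cc(OC)c1OCc1ccccc1 | starting material
2 | [4-(benzyloxy)-3,5-dimethoxyphenyl]methanol | COc1cc(CO)cc(OC)c1OCc1ccccc1 | intermediate
3 | 2-(benzyloxy)-5-(bromomethyl)-1,3-dimethoxybenzene | COc1cc(CBr)cc(OC)c1OCc1ccccc1 | intermediate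
4 | tert-butyl N-[(3S)-5-oxooxolan-3-yl]carbamate | CC(C)(C)OC(=O)N[C@@H]1COC(=O)C1 | starting material
5 | N,O-dilithio dianion of 4 (lithium enolate, N-lithiated carbamate) | CC(C)(C)OC(=O)N([Li])[C@@H]1COC(O[Li])=C1 | intermediate (not isolated)
6 | tert-butyl N-[(3S,4S)-4-{[4-(benzyloxy)-3,5-dimethoxyphenyl]methyl}-5-oxooxolan-3-yl]carbamate | O=C1OC[C@@H](NC(=O)OC(C)(C)C)[C@@H]1Cc1cc(OC)c(OCc2ccccc2)c(OC)c1 | intermediate
7 | tert-butyl N-[(2S,3S)-3-{[4-(benzyloxy)-3,5-dimethoxyphenyl]methyl}-1,4-dihydroxybutan-2-yl]carbamate | OC[C@@H](NC(=O)OC(C)(C)C)[C@@H](CO)Cc1cc(OC)c(OCc2ccccc2)c(OC)c1 | intermediate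
8 | (4S)-4-[(2S)-1-[4-(benzyloxy)-3,5-dimethoxyphenyl]-3-hydroxypropan-2-yl]-1,3-oxazolidin-2-one | O=C1OC[C@@H](N1)[C@@H](CO)Cc1cc(OC)c(OCc2ccccc2)c(OC)c1 | intermediate
9 | N-acyliminium ion from 8 and 1 (trifluoroacetate counter-ion) | O=C1OC[C@@H]([N+]1=Cc1cc(OC)c(OCc2ccccc2)c(OC)c1)[C@@H](CO)Cc1cc(OC)c(OCc2ccccc2)c(OC)c1 | intermediate (not isolated)
10 | cyclic carbamate linking N2 to the 3-CH2O of [(3S,4S)-8-(benzyloxy)-1-[4-(benzyloxy)-3,5-dimethoxyphenyl]-7,9-dimethoxy-2,3,4,5-tetrahydro-1H-2-benzazepine-3,4-diyl]dimethanol, 4-CH2OH free, both C1 epimers | O=C1OC[C@H]2N1C(c1cc(OC)c(OCc3ccccc3)c(OC)c1)c1c(OC)c(OCc3ccccc3)c(OC)cc1C[C@@H]2CO | intermediate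
11 | 4-CH2O-benzyl ether of 10, both C1 epimers | O=C1OC[C@H]2N1C(c1cc(OC)c(OCc3ccccc3)c(OC)c1)c1c(OC)c(OCc3ccccc3)c(OC)cc1C[C@@H]2COCc1ccccc1 | intermediate
12 | [(3S,4S)-8-(benzyloxy)-1-[4-(benzyloxy)-3,5-dimethoxyphenyl]-4-[(benzyloxy)methyl]-7,9-dimethoxy-2,3,4,5-tetrahydro-1H-2-benzazepin-3-yl]methanol, both C1 epimers | OC[C@H]1NC(c2cc(OC)c(OCc3ccccc3)c(OC)c2)c2c(OC)c(OCc3ccccc3)c(OC)cc2C[C@@H]1COCc1ccccc1 | intermediate
13 | N-amination adduct of 12: N2 bears N(OBn)C(=O)C6H4-4-CF3 | OC[C@H]1N(N(OCc2ccccc2)C(=O)c2ccc(cc2)C(F)(F)F)C(c2cc(OC)c(OCc3ccccc3)c(OC)c2)c2c(OC)c(OCc3ccccc3)c(OC)cc2C[C@@H]1COCc1ccccc1 | intermediate (not isolated)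
14 | isodiazene (1,1-diazene) of 12 | OC[C@H]1[N+](=[N-])C(c2cc(OC)c(OCc3ccccc3)c(OC)c2)c2c(OC)c(OCc3ccccc3)c(OC)cc2C[C@@H]1COCc1ccccc1 | intermediate (not isolated)
15 | 1,6-diradical after loss of N2: diarylmethyl radical at C1, secondary alkyl radical at C2, C3 (R) | OC[CH][C@@H](COCc1ccccc1)Cc1cc(OC)c(OCc2ccccc2)c(OC)c1[CH]c1cc(OC)c(OCc2ccccc2)c(OC)c1 | intermediate (not isolated)
16 | [(1R,2S,3S)-7-(benzyloxy)-1-[4-(benzyloxy)-3,5-dimethoxyphenyl]-3-[(benzyloxy)methyl]-6,8-dimethoxy-1,2,3,4-tetrahydronaphthalen-2-yl]methanol | COc1cc([C@@H]2c3c(cc(OC)c(OCc4ccccc4)c3OC)C[C@H](COCc3ccccc3)[C@H]2CO)cc(OC)c1OCc1ccccc1 | intermediate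
17 | sodium [(1R,2S,3S)-7-(benzyloxy)-1-[4-(benzyloxy)-3,5-dimethoxyphenyl]-3-[(benzyloxy)methyl]-6,8-dimethoxy-1,2,3,4-tetrahydronaphthalen-2-yl]methyl sulfate | COc1cc([C@@H]2c3c(cc(OC)c(OCc4ccccc4)c3OC)C[C@H](COCc3ccccc3)[C@H]2COS(=O)(=O)[O-])cc(OC)c1OCc1ccccc1.[Na+] | intermediate
18 | sodium [(1R,2S,3S)-7-hydroxy-1-(4-hydroxy-3,5-dimethoxyphenyl)-3-(hydroxymethyl)-6,8-dimethoxy-1,2,3,4-tetrahydronaphthalen-2-yl]methyl sulfate | COc1cc([C@@H]2c3c(cc(OC)c(O)c3OC)C[C@H](CO)[C@H]2COS(=O)(=O)[O-])cc(OC)c1O.[Na+] | intermediate (not isolated)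
19 | [(1R,2S,3S)-7-hydroxy-1-(4-hydroxy-3,5-dimethoxyphenyl)-3-(hydroxymethyl)-6,8-dimethoxy-1,2,3,4-tetrahydronaphthalen-2-yl]methyl hydrogen sulfate | COc1cc([C@@H]2c3c(cc(OC)c(O)c3OC)C[C@H](CO)[C@H]2COS(=O)(=O)O)cc(OC)c1O | target

## Step count and least certain steps

Total: 11 steps. Longest linear sequence: 11 steps (1 → 2 → 3 → 6 → 7 → 8 → 10 → 11 → 12 → 16 → 17 → 19); 9 steps from 4.

**Step 9 (key step).** Three processes may go wrong.
- Hydrogen transfer inside the radical pair (from C3–H to C1) may compete with recombination and give a ring-opened alkene.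
- Bond formation may occur with incomplete facial selectivity at C1 or C2, because both centres are planar at the moment of closure and only the tether and the C3 substituent bias them.
- Amination of the doubly α-branched nitrogen may be slow.

Fallback, from 3 (with 1) to 16, without the nitrogen: commercial (S)-4-benzyl-1,3-oxazolidin-2-one is acylated with mono-tert-butyl succinate (PivCl, Et3N, LiCl) to tert-butyl 4-[(4S)-4-benzyl-2-oxo-1,3-oxazolidin-3-yl]-4-oxobutanoate F1. Its sodium enolate (NaHMDS, THF, −78 °C) is alkylated with 3 anti to the auxiliary benzyl group to give tert-butyl (3S)-3-{[4-(benzyloxy)-3,5-dimethoxyphenyl]methyl}-4-[(4S)-4-benzyl-2-oxo-1,3-oxazolidin-3-yl]-4-oxobutanoate F2, which sets C3. LiBH4 removes the auxiliary and gives tert-butyl (3S)-3-{[4-(benzyloxy)-3,5-dimethoxyphenyl]methyl}-4-hydroxybutanoate F3, and BnBr/Ag2O masks O3a as tert-butyl (3S)-4-(benzyloxy)-3-{[4-(benzyloxy)-3,5-dimethoxyphenyl]methyl}butanoate F4. The lithium enolate of F4 (LDA, −78 °C) adds to 1 to give the β-hydroxy ester tert-butyl (3S)-2-{[4-(benzyloxy)-3,5-dimethoxyphenyl](hydroxy)methyl}-3-[(benzyloxy)methyl]-4-[4-(benzyloxy)-3,5-dimethoxyphenyl]butanoate F5. BF3·OEt2 at −40 °C ionises the benzylic alcohol, the cation closes ring B by Friedel–Crafts alkylation at C8a, and catalytic KOtBu equilibrates C2 to the all-trans ester tert-butyl (1R,2S,3S)-7-(benzyloxy)-1-[4-(benzyloxy)-3,5-dimethoxyphenyl]-3-[(benzyloxy)methyl]-6,8-dimethoxy-1,2,3,4-tetrahydronaphthalene-2-carboxylate F6. LiAlH4 reduces F6 to 16.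

**Step 6.** The N-acyliminium ion may be held reversibly by the free hydroxyl or by a second carbamate instead of undergoing the slower seven-membered closure onto a ring position flanked by a methoxy group; prolonged acid may also start to cleave the aryl benzyl ethers.

Fallback, from 8 to 12, closing the ring with an unhindered one-carbon electrophile and bringing ring C in as a nucleophile: 8 is cyclised with paraformaldehyde and TFA to the C1-unsubstituted tricyclic carbamate F7 (cyclic carbamate linking N2 to the 3-CH2O of [(3S,4S)-8-(benzyloxy)-7,9-dimethoxy-2,3,4,5-tetrahydro-1H-2-benzazepine-3,4-diyl]dimethanol). NaH/BnBr gives its 4-CH2O-benzyl ether F8, and KOH hydrolysis gives [(3S,4S)-8-(benzyloxy)-4-[(benzyloxy)methyl]-7,9-dimethoxy-2,3,4,5-tetrahydro-1H-2-benzazepin-3-yl]methanol F9. N-Chlorination (NCS) and dehydrochlorination (DBU) give the conjugated cyclic aldimine [(3S,4S)-8-(benzyloxy)-4-[(benzyloxy)methyl]-7,9-dimethoxy-4,5-dihydro-3H-2-benzazepin-3-yl]methanol F10. 2-(Benzyloxy)-5-bromo-1,3-dimethoxybenzene F11 (from commercial 4-bromo-2,6-dimethoxyphenol, BnBr, K2CO3) is lithiated with n-BuLi at −78 °C, and the aryllithium (2.2 equiv) adds to F10 to give 12; either C1 epimer serves.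

**Step 5.** Closure through the O3a alkoxide (six-membered cyclic carbamate) or O-to-O carbamoyl migration would invert the distinction of the two arms, and the error would only show after step 10.

Fallback, from 6 to 8, making the closure unambiguous by keeping C3a at the acid level: LiOH (THF/H2O) opens the lactone to lithium (2S,3S)-2-{[4-(benzyloxy)-3,5-dimethoxyphenyl]methyl}-3-[(tert-butoxycarbonyl)amino]-4-hydroxybutanoate F12, in which O2a–H is the only hydroxyl. KOtBu in THF closes the oxazolidinone, and acidification gives (2S)-3-[4-(benzyloxy)-3,5-dimethoxyphenyl]-2-[(4S)-2-oxo-1,3-oxazolidin-4-yl]propanoic acid F13. BH3·THF reduces the carboxylic acid chemoselectively to 8.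

## Further compounds

F1 | step 9 | tert-butyl 4-[(4S)-4-benzyl-2-oxo-1,3-oxazolidin-3-yl]-4-oxobutanoate | CC(C)(C)OC(=O)CCC(=O)N1[C@@H](Cc2ccccc2)COC1=O
F2 | step 9 | tert-butyl (3S)-3-{[4-(benzyloxy)-3,5-dimethoxyphenyl]methyl}-4-[(4S)-4-benzyl-2-oxo-1,3-oxazolidin-3-yl]-4-oxobutanoate | CC(C)(C)OC(=O)C[C@H](Cc1cc(OC)c(OCc2ccccc2)c(OC)c1)C(=O)N1[C@@H](Cc2ccccc2)COC1=O
F3 | step 9 | tert-butyl (3S)-3-{[4-(benzyloxy)-3,5-dimethoxyphenyl]methyl}-4-hydroxybutanoate | OC[C@@H](Cc1cc(OC)c(OCc2ccccc2)c(OC)c1)CC(=O)OC(C)(C)C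
F4 | step 9 | tert-butyl (3S)-4-(benzyloxy)-3-{[4-(benzyloxy)-3,5-dimethoxyphenyl]methyl}butanoate | c1ccccc1COC[C@@H](Cc1cc(OC)c(OCc2ccccc2)c(OC)c1)CC(=O)OC(C)(C)C
F5 | step 9 | tert-butyl (3S)-2-{[4-(benzyloxy)-3,5-dimethoxyphenyl](hydroxy)methyl}-3-[(benzyloxy)methyl]-4-[4-(benzyloxy)-3,5-dimethoxyphenyl]butanoate (mixture at C2 and the carbinol carbon) | c1ccccc1COC[C@@H](Cc1cc(OC)c(OCc2ccccc2)c(OC)c1)C(C(O)c1cc(OC)c(OCc2ccccc2)c(OC)c1)C(=O)OC(C)(C)C
F6 | step 9 | tert-butyl (1R,2S,3S)-7-(benzyloxy)-1-[4-(benzyloxy)-3,5-dimethoxyphenyl]-3-[(benzyloxy)methyl]-6,8-dimethoxy-1,2,3,4-tetrahydronaphthalene-2-carboxylate | COc1cc(cc(OC)c1OCc1ccccc1)[C@@H]1c2c(OC)c(OCc3ccccc3)c(OC)cc2C[C@H](COCc2ccccc2)[C@H]1C(=O)OC(C)(C)C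
F7 | step 6 | cyclic carbamate linking N2 to the 3-CH2O of [(3S,4S)-8-(benzyloxy)-7,9-dimethoxy-2,3,4,5-tetrahydro-1H-2-benzazepine-3,4-diyl]dimethanol, 4-CH2OH free | O=C1OC[C@H]2N1Cc1c(OC)c(OCc3ccccc3)c(OC)cc1C[C@@H]2CO
F8 | step 6 | 4-CH2O-benzyl ether of F7 | O=C1OC[C@H]2N1Cc1c(OC)c(OCc3ccccc3)c(OC)cc1C[C@@H]2COCc1ccccc1
F9 | step 6 | [(3S,4S)-8-(benzyloxy)-4-[(benzyloxy)methyl]-7,9-dimethoxy-2,3,4,5-tetrahydro-1H-2-benzazepin-3-yl]methanol | OC[C@H]1NCc2c(OC)c(OCc3ccccc3)c(OC)cc2C[C@@H]1COCc1ccccc1
F10 | step 6 | [(3S,4S)-8-(benzyloxy)-4-[(benzyloxy)methyl]-7,9-dimethoxy-4,5-dihydro-3H-2-benzazepin-3-yl]methanol | OC[C@H]1N=Cc2c(OC)c(OCc3ccccc3)c(OC)cc2C[C@@H]1COCc1ccccc1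
F11 | step 6 | 2-(benzyloxy)-5-bromo-1,3-dimethoxybenzene | COc1cc(Br)cc(OC)c1OCc1ccccc1
F12 | step 5 | lithium (2S,3S)-2-{[4-(benzyloxy)-3,5-dimethoxyphenyl]methyl}-3-[(tert-butoxycarbonyl)amino]-4-hydroxybutanoate | [Li+].[O-]C(=O)[C@@H](Cc1cc(OC)c(OCc2ccccc2)c(OC)c1)[C@@H](CO)NC(=O)OC(C)(C)C
F13 | step 5 | (2S)-3-[4-(benzyloxy)-3,5-dimethoxyphenyl]-2-[(4S)-2-oxo-1,3-oxazolidin-4-yl]propanoic acid | O=C1OC[C@@H](N1)[C@@H](C(=O)O)Cc1cc(OC)c(OCc2ccccc2)c(OC)c1
A1 | alternative 1 | (3R,4S)-3-{[4-(benzyloxy)-3,5-dimethoxyphenyl](hydroxy)methyl}-4-{[4-(benzyloxy)-3,5-dimethoxyphenyl]methyl}oxolan-2-one | O=C1OC[C@@H](Cc2cc(OC)c(OCc3ccccc3)c(OC)c2)[C@@H]1C(O)c1cc(OC)c(OCc2ccccc2)c(OC)c1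
A2 | alternative 1 | trans-fused aryltetralin γ-lactone, carbonyl on the C2 arm and O–CH2 on the C3 arm, (1R,2S,3S) in tetralin numbering, phenols as benzyl ethers | COc1cc(cc(OC)c1OCc1ccccc1)[C@@H]1c2c(OC)c(OCc3ccccc3)c(OC)cc2C[C@@H]2COC(=O)[C@@H]12
A3 | alternative 2 | dimethyl (1R,2S)-7-hydroxy-1-(4-hydroxy-3,5-dimethoxyphenyl)-6,8-dimethoxy-1,2-dihydronaphthalene-2,3-dicarboxylate (formed as the racemate) | COc1cc([C@@H]2c3c(cc(OC)c(O)c3OC)C=C(C(=O)OC)[C@H]2C(=O)OC)cc(OC)c1O
A4 | alternative 3 | 6-(benzyloxy)-1-[4-(benzyloxy)-3,5-dimethoxyphenyl]-5,7-dimethoxy-1,3-dihydro-2-benzothiophene 2,2-dioxide (racemic) | COc1cc(cc(OC)c1OCc1ccccc1)C1c2c(OC)c(OCc3ccccc3)c(OC)cc2CS1(=O)=O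
A5 | alternative 3 | dimethyl (1R,2S,3S)-7-(benzyloxy)-1-[4-(benzyloxy)-3,5-dimethoxyphenyl]-6,8-dimethoxy-1,2,3,4-tetrahydronaphthalene-2,3-dicarboxylate | COc1cc(cc(OC)c1OCc1ccccc1)[C@@H]1c2c(OC)c(OCc3ccccc3)c(OC)cc2C[C@H](C(=O)OC)[C@H]1C(=O)OC
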